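The trimer is cut at its two interflavan bonds into two epicatechin-gallate units (from (−)-epicatechin and tri-O-benzylgallic acid) and a catechin unit built de novo. The key step makes the catechin pyran ring C by a chiral-acid-catalysed oxa-Povarov [4+2]: an open-chain aryloxy(aryl)methyl pivalate ionises to the cationic 2-oxadiene C4a=C8a–O1(+)=C2, which adds (E)-2-ethoxyvinyl-Bpin, forming C2–C3 and C4–C4a at once. It exploits the aryl ether O1 of ring C and the symmetric phloroglucinol ring A, whose two equivalent ortho carbons make the closure unambiguous. Boron at C3 becomes the hydroxyl, ethoxy at C4 is removed. Bromine caps and orthogonal O/S leaving groups at C4 then control the 4→6 and 4→8 unions.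

Key step: step 2

Assumption: the sense of induction of the chiral acid in step 2 cannot be predicted with confidence; whichever catalyst enantiomer delivers 6 as drawn in a test run would be used.

Step 1
Reactants: 1 3,4-bis(benzyloxy)benzaldehyde; 2 3,5-bis(benzyloxy)phenol
Product: 4 [3,4-bis(benzyloxy)phenyl][3,5-bis(benzyloxy)phenoxy]methyl pivalate (racemic), via α-chlorobenzyl pivalate 3 (not isolated)
Conditions: PivCl, ZnCl2 (2 mol %), CH2Cl2, 0 °C to rt; then 2, K2CO3, MeCN, 0 °C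
Reagents that add atoms: pivaloyl chloride, CC(C)(C)C(Cl)=O
Why: Acid chlorides add across aromatic aldehydes under ZnCl2 catalysis to give α-chloroalkyl esters, and this SN1-active benzylic chloride should O-alkylate the phenoxide (Williamson-type acyloxyalkylation); the hindered pivalate resists acyl transfer, and the racemic stereocentre is erased in step 2.

Step 2
Reactants: 4 [3,4-bis(benzyloxy)phenyl][3,5-bis(benzyloxy)phenoxy]methyl pivalate; 5 2-[(E)-2-ethoxyethenyl]-4,4,5,5-tetramethyl-1,3,2-dioxaborolane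
Product: 6 (2S,3S,4S)-5,7-bis(benzyloxy)-2-[3,4-bis(benzyloxy)phenyl]-4-ethoxy-3-(4,4,5,5-tetramethyl-1,3,2-dioxaborolan-2-yl)chromane (2,3-trans, 3,4-trans)
Conditions: 3,3'-bis(2,4,6-triisopropylphenyl)-1,1'-binaphthalene-2,2'-diyl N-(trifluoromethylsulfonyl)phosphoramide (5 mol %, of the handedness that delivers (2S,3S,4S)-6), 5 (2 equiv), 4 Å molecular sieves, toluene, −78 to −40 °C
Reagents that add atoms: none
Why: Proposed new method: the chiral N-triflyl phosphoramide should protonate the pivalate carbonyl of 4 so that pivalic acid leaves and the (E)-aryloxocarbenium ion, a cationic 2-oxadiene C4a=C8a–O1(+)=C2, forms as a contact ion pair with the chiral anion; enol ether 5, polarised by its ethoxy group, attacks C2 through its boron-bearing carbon (new C2–C3 bond), the developing ethoxycarbenium carbon C4 is captured by the ortho carbon C4a of ring A (new C4–C4a bond), and the proton lost on rearomatisation regenerates the acid. The closest known reaction types are the oxa-Povarov reaction (SnCl4-promoted, racemic, from phenol-derived mixed acetals and alkenes) and the chiral-phosphoric-acid-catalysed Povarov reaction of (E)-β-substituted enecarbamates, which is enantioselective and gives the all-trans 2,3,4-trisubstituted ring. Ring C closes as a formal inverse-electron-demand [4+2] cycloaddition, or, if the process is stepwise, by 6-exo-trig Friedel–Crafts attack of C4a on the oxocarbenium carbon C4. C2 and C3 are both set when the C2–C3 bond forms: the E geometry of 5 with an endo ethoxy group should place aryl, boryl and ethoxy all equatorial (2,3-trans, 3,4-trans), and the face of the oxocarbenium ion is selected by the confined chiral anion; C4 is set too but is erased in step 4. The step needs regioselectivity in the alkene (secured by the ethoxy group, which makes the boron-bearing carbon the nucleophile), a single site of ring closure (secured by the symmetry of ring A, whose two ortho carbons are equivalent) and ionisation towards the aryl oxocarbenium ion (secured by pivalate being a far better leaving group than the aryloxide). Catalytic acid and low temperature should keep the β-ethoxy boronate product from ionising at C4 and eliminating boron.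

Step 3
Reactants: 6 the 3-boryl-4-ethoxyflavan
Product: 7 (2R,3S,4R)-5,7-bis(benzyloxy)-2-[3,4-bis(benzyloxy)phenyl]-4-ethoxychroman-3-ol
Conditions: 30 % H2O2, 1 M NaOH, THF, 0 °C
Reagents that add atoms: hydrogen peroxide, OO
Why: Alkaline peroxide oxidation of a secondary alkylboronic ester proceeds by 1,2-migration of carbon from boron to oxygen with retention, so the equatorial boryl group becomes the catechin 3-hydroxyl (3S, trans to the 2-aryl group); this is the standard oxidation after hydroboration of enol ethers, where a β-alkoxy group is tolerated.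

Step 4
Reactants: 7 the 4-ethoxyflavan-3-ol
Product: 8 (2R,3S)-5,7-bis(benzyloxy)-2-[3,4-bis(benzyloxy)phenyl]chroman-3-ol (5,7,3',4'-tetra-O-benzyl-(+)-catechin)
Conditions: Et3SiH (10 equiv), CF3CO2H (3 equiv), CH2Cl2, −40 to 0 °C, high dilution
Reagents that add atoms: none
Why: Ionic hydrogenation: acid ionises the C4–OEt bond to the benzylic cation stabilised by O1 and the 5,7-dioxygenated ring A, and excess silane delivers hydride faster than another ring A can attack, removing the C4 stereocentre and leaving C2 and C3 untouched.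

Step 5
Reactants: 9 (−)-epicatechin
Product: 10 (2R,3R)-5,7-bis(benzyloxy)-2-[3,4-bis(benzyloxy)phenyl]chroman-3-ol (5,7,3',4'-tetra-O-benzyl-(−)-epicatechin)
Conditions: BnBr (4.2 equiv), K2CO3, DMF, 0 °C to rt, N2
Reagents that add atoms: benzyl bromide, BrCc1ccccc1
Why: Williamson benzylation of the four phenols with K2CO3 should leave the far less acidic secondary 3-hydroxyl free, and the low temperature and exclusion of air guard against base-induced epimerisation at C2.

Step 6
Reactants: 10 5,7,3',4'-tetra-O-benzyl-(−)-epicatechin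
Product: 11 (2R,3R,4S)-5,7-bis(benzyloxy)-2-[3,4-bis(benzyloxy)phenyl]-4-(2-ethoxyethoxy)chroman-3-ol (4β ether, 3,4-trans)
Conditions: DDQ (2 equiv), 2-ethoxyethanol (5 equiv), CH2Cl2, rt
Reagents that add atoms: 2-ethoxyethanol, CCOCCO
Why: DDQ abstracts hydride from C4, which is benzylic to the trioxygenated ring A, and 2-ethoxyethanol traps the cation from the face anti to the cis-disposed 2-aryl and 3-hydroxyl groups (oxidative benzylic C–H etherification), setting the 3,4-trans (4β, 4S) ether.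

Step 7
Reactants: 11 the 4β-(2-ethoxyethoxy) tetra-O-benzyl epicatechin; 12 3,4,5-tris(benzyloxy)benzoic acid
Product: 13 (2R,3R,4S)-5,7-bis(benzyloxy)-2-[3,4-bis(benzyloxy)phenyl]-4-(2-ethoxyethoxy)chroman-3-yl 3,4,5-tris(benzyloxy)benzoate (4β ether, 3,4-trans)
Conditions: 12 (1.5 equiv), DCC (1.5 equiv), DMAP (0.2 equiv), CH2Cl2, 0 °C to rt
Reagents that add atoms: none
Why: Steglich esterification: the O-acylisourea of 12 is relayed by DMAP as the acylpyridinium ion to the hindered secondary 3-hydroxyl, with retention at C3 because the C3–O bond is not broken, and the neutral conditions spare the acid-labile C4 ether.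

Step 8
Reactants: 13 the 4β-(2-ethoxyethoxy) ether gallate
Product: 14 the 6,8-dibromo derivative of 13 (2R,3R,4S)
Conditions: NBS (2.2 equiv), CH2Cl2, −20 °C to rt
Reagents that add atoms: N-bromosuccinimide, O=C1CCC(=O)N1Br
Why: Electrophilic aromatic bromination occurs on the phloroglucinol-type ring A, the most electron-rich ring, at both free positions C6 and C8, so the future upper unit keeps no nucleophilic site.

Step 9
Reactants: 13 the 4β-(2-ethoxyethoxy) ether gallate
Product: 15 the 8-bromo derivative of 13 (2R,3R,4S)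
Conditions: NBS (1.0 equiv), CH2Cl2, −78 to −20 °C
Reagents that add atoms: N-bromosuccinimide, O=C1CCC(=O)N1Br
Why: With one equivalent of NBS at low temperature, electrophilic bromination of benzylated flavan-3-ols should take C8 (flanked by O1 and one benzyloxy group) in preference to the more hindered C6, leaving C6 as the only nucleophilic carbon.

Step 10
Reactants: 15 the 8-bromo 4β-(2-ethoxyethoxy) ether
Product: 16 (2R,3S,4S)-5,7-bis(benzyloxy)-2-[3,4-bis(benzyloxy)phenyl]-8-bromo-4-[(4-methylphenyl)sulfanyl]chroman-3-yl 3,4,5-tris(benzyloxy)benzoate (4β thioether, 3,4-trans)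
Conditions: 4-MeC6H4SH (3 equiv), BF3·OEt2 (0.5 equiv), CH2Cl2, −78 °C
Reagents that add atoms: 4-methylbenzenethiol, Cc1ccc(S)cc1
Why: Lewis-acid-mediated SN1 exchange at C4 through the ring-A-stabilised cation: excess thiol captures the cation anti to the 3-O-galloyl group, installing a leaving group that is inert to BF3·OEt2 at low temperature (orthogonal activation).

Step 11
Reactants: 14 the 6,8-dibromo 4β-(2-ethoxyethoxy) ether; 16 the 8-bromo 4β-thioether
Product: 17 protected dimer: upper unit 6,8-dibromo-hepta-O-benzyl epicatechin gallate bonded from C4 (4β, 3,4-trans) to C6 of the lower unit, 8-bromo-hepta-O-benzyl epicatechin gallate carrying the 4β-(4-methylphenyl)sulfanyl group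
Conditions: BF3·OEt2 (0.5 equiv), 16 (1.5 equiv), 4 Å molecular sieves, CH2Cl2, −78 to −30 °C
Reagents that add atoms: none
Why: Friedel–Crafts-type flavan coupling: the hard Lewis acid ionises only the C4–O bond of 14, the cation is attacked by C6 of 16 (C8 is blocked, the thioether is inert), and attack anti to the participating 3-O-galloyl group sets the 3,4-trans (4β) bond; 14 has no nucleophilic carbon and cannot oligomerise.

Step 12
Reactants: 17 the protected dimer; 8 tetra-O-benzyl-(+)-catechin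
Product: 18 protected trimer: 17 in which the sulfanyl group is replaced, with 4β (3,4-trans) geometry, by C8 of tetra-O-benzyl-(+)-catechin (2R,3S, free 3-OH)
Conditions: AgOSO2CF3 (1.5 equiv), 2,6-di-tert-butyl-4-methylpyridine (2 equiv), 8 (3 equiv), 4 Å molecular sieves, CH2Cl2, −40 to 0 °C, dark
Reagents that add atoms: none
Why: Thiophilic activation: AgOSO2CF3 ionises the C4–S bond of 17, and C8 of 8 (more reactive and less hindered than C6) attacks the cation anti to the 3-O-galloyl group to give the 4β→8 bond; every other ring-A position of 17 is capped, and the hindered base takes up triflic acid so the interflavan bonds are not scrambled.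

Step 13
Reactants: 18 the protected trimer
Product: 19 CNP0112921.1
Conditions: H2 (1 atm), Pd(OH)2/C, Et3N (3.3 equiv), THF/MeOH/H2O, rt
Reagents that add atoms: none
Why: Heterogeneous hydrogenolysis should cleave all eighteen benzyl ethers and the three aryl C–Br bonds in one operation, the amine taking up HBr; the gallate esters, the O1–C2 bonds and the interflavan bonds are stable under these conditions, so no stereocentre is touched.

Compound list
1 | 3,4-bis(benzyloxy)benzaldehyde | O=Cc1ccc(OCc2ccccc2)c(OCc2ccccc2)c1 | starting material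
2 | 3,5-bis(benzyloxy)phenol | Oc1cc(OCc2ccccc2)cc(OCc2ccccc2)c1 | starting material
3 | [3,4-bis(benzyloxy)phenyl](chloro)methyl pivalate (racemic, not isolated) | CC(C)(C)C(=O)OC(Cl)c1ccc(OCc2ccccc2)c(OCc2ccccc2)c1 | intermediate
4 | [3,4-bis(benzyloxy)phenyl][3,5-bis(benzyloxy)phenoxy]methyl pivalate (racemic) | CC(C)(C)C(=O)OC(Oc1cc(OCc2ccccc2)cc(OCc2ccccc2)c1)c1ccc(OCc2ccccc2)c(OCc2ccccc2)c1 | intermediate
5 | 2-[(E)-2-ethoxyethenyl]-4,4,5,5-tetramethyl-1,3,2-dioxaborolane | CCO/C=C/B1OC(C)(C)C(C)(C)O1 | starting material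
6 | (2S,3S,4S)-5,7-bis(benzyloxy)-2-[3,4-bis(benzyloxy)phenyl]-4-ethoxy-3-(pinacolatoboryl)chromane | CC1(C)OB(OC1(C)C)[C@H]1[C@H](OCC)c2c(OCc3ccccc3)cc(OCc3ccccc3)cc2O[C@@H]1c1ccc(OCc2ccccc2)c(OCc2ccccc2)c1 | intermediate
7 | (2R,3S,4R)-5,7-bis(benzyloxy)-2-[3,4-bis(benzyloxy)phenyl]-4-ethoxychroman-3-ol | O[C@H]1[C@H](OCC)c2c(OCc3ccccc3)cc(OCc3ccccc3)cc2O[C@@H]1c1ccc(OCc2ccccc2)c(OCc2ccccc2)c1 | intermediate
8 | 5,7,3',4'-tetra-O-benzyl-(+)-catechin (2R,3S) | O[C@H]1Cc2c(OCc3ccccc3)cc(OCc3ccccc3)cc2O[C@@H]1c1ccc(OCc2ccccc2)c(OCc2ccccc2)c1 | intermediate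
9 | (−)-epicatechin (2R,3R) | O[C@@H]1Cc2c(O)cc(O)cc2O[C@@H]1c1ccc(O)c(O)c1 | starting material
10 | 5,7,3',4'-tetra-O-benzyl-(−)-epicatechin (2R,3R) | O[C@@H]1Cc2c(OCc3ccccc3)cc(OCc3ccccc3)cc2O[C@@H]1c1ccc(OCc2ccccc2)c(OCc2ccccc2)c1 | intermediate
11 | 4β-(2-ethoxyethoxy)-5,7,3',4'-tetra-O-benzyl-epicatechin (2R,3R,4S) | O[C@@H]1[C@@H](OCCOCC)c2c(OCc3ccccc3)cc(OCc3ccccc3)cc2O[C@@H]1c1ccc(OCc2ccccc2)c(OCc2ccccc2)c1 | intermediate
12 | 3,4,5-tris(benzyloxy)benzoic acid | O=C(O)c1cc(OCc2ccccc2)c(OCc2ccccc2)c(OCc2ccccc2)c1 | starting material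
13 | 4β-(2-ethoxyethoxy)-hepta-O-benzyl epicatechin 3-O-gallate (2R,3R,4S) | O=C(O[C@@H]1[C@@H](OCCOCC)c2c(OCc3ccccc3)cc(OCc3ccccc3)cc2O[C@@H]1c1ccc(OCc2ccccc2)c(OCc2ccccc2)c1)c1cc(OCc2ccccc2)c(OCc2ccccc2)c(OCc2ccccc2)c1 | intermediate
14 | 6,8-dibromo derivative of 13 (2R,3R,4S) | O=C(O[C@@H]1[C@@H](OCCOCC)c2c(OCc3ccccc3)c(Br)c(OCc3ccccc3)c(Br)c2O[C@@H]1c1ccc(OCc2ccccc2)c(OCc2ccccc2)c1)c1cc(OCc2ccccc2)c(OCc2ccccc2)c(OCc2ccccc2)c1 | intermediate
15 | 8-bromo derivative of 13 (2R,3R,4S) | O=C(O[C@@H]1[C@@H](OCCOCC)c2c(OCc3ccccc3)cc(OCc3ccccc3)c(Br)c2O[C@@H]1c1ccc(OCc2ccccc2)c(OCc2ccccc2)c1)c1cc(OCc2ccccc2)c(OCc2ccccc2)c(OCc2ccccc2)c1 | intermediate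
16 | 8-bromo-4β-[(4-methylphenyl)sulfanyl]-hepta-O-benzyl epicatechin gallate (2R,3S,4S) | O=C(O[C@@H]1[C@@H](Sc2ccc(C)cc2)c2c(OCc3ccccc3)cc(OCc3ccccc3)c(Br)c2O[C@@H]1c1ccc(OCc2ccccc2)c(OCc2ccccc2)c1)c1cc(OCc2ccccc2)c(OCc2ccccc2)c(OCc2ccccc2)c1 | intermediate
17 | protected dimer: 6,8-dibromo-hepta-O-benzyl epicatechin gallate-(4β→6)-8-bromo-4β-[(4-methylphenyl)sulfanyl]-hepta-O-benzyl epicatechin gallate | O=C(O[C@@H]1[C@@H](c2c(OCc3ccccc3)c(Br)c3c(c2OCc2ccccc2)[C@H](Sc2ccc(C)cc2)[C@@H](OC(=O)c2cc(OCc4ccccc4)c(OCc4ccccc4)c(OCc4ccccc4)c2)[C@@H](c2ccc(OCc4ccccc4)c(OCc4ccccc4)c2)O3)c2c(OCc3ccccc3)c(Br)c(OCc3ccccc3)c(Br)c2O[C@@H]1c1ccc(OCc2ccccc2)c(OCc2ccccc2)c1)c1cc(OCc2ccccc2)c(OCc2ccccc2)c(OCc2ccccc2)c1 | intermediate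
18 | protected trimer | O=C(O[C@@H]1[C@@H](c2c(OCc3ccccc3)c(Br)c3c(c2OCc2ccccc2)[C@H](c2c(OCc5ccccc5)cc(OCc5ccccc5)c4c2O[C@H](c2ccc(OCc5ccccc5)c(OCc5ccccc5)c2)[C@@H](O)C4)[C@@H](OC(=O)c2cc(OCc4ccccc4)c(OCc4ccccc4)c(OCc4ccccc4)c2)[C@@H](c2ccc(OCc4ccccc4)c(OCc4ccccc4)c2)O3)c2c(OCc3ccccc3)c(Br)c(OCc3ccccc3)c(Br)c2O[C@@H]1c1ccc(OCc2ccccc2)c(OCc2ccccc2)c1)c1cc(OCc2ccccc2)c(OCc2ccccc2)c(OCc2ccccc2)c1 | intermediate
19 | target | O=C(O[C@@H]1[C@@H](c2c(O)cc3c(c2O)[C@H](c2c(O)cc(O)c4c2O[C@H](c2ccc(O)c(O)c2)[C@@H](O)C4)[C@@H](OC(=O)c2cc(O)c(O)c(O)c2)[C@@H](c2ccc(O)c(O)c2)O3)c2c(O)cc(O)cc2O[C@@H]1c1ccc(O)c(O)c1)c1cc(O)c(O)c(O)c1 | target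

Total step count: 13. Longest linear sequence: 8 steps (9 → 10 → 11 → 13 → 15 → 16 → 17 → 18 → 19; steps 5, 6, 7, 9, 10, 11, 12, 13).

Steps most likely to fail

Step 2 (Proposed new method). The chiral anion may discriminate the faces of the oxocarbenium ion poorly, giving low enantiomeric purity, or endo/exo control may erode the trans,trans selectivity. The fallback uses known chemistry and sets out from 4. The racemic oxa-Povarov reaction of 4 with 5 promoted by SnCl4 (CH2Cl2, −78 °C) should give the racemic trans,trans cycloadduct F1. H2O2/NaOH then gives the racemic 4-ethoxyflavan-3-ol F2, and Et3SiH/CF3CO2H gives racemic tetra-O-benzylcatechin F3. F3 is resolved by preparative chromatography on an amylose tris(3,5-dimethylphenylcarbamate) stationary phase, and the (2R,3S) enantiomer rejoins the route at 8.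

Step 11. Ionisation of the doubly brominated electrophile may be sluggish and attack by the hindered, bromine-deactivated C6 slow, so that the Lewis acid degrades the 4-alkoxy group or begins to activate the thioether. The fallback reverses the two leaving groups and sets out from 14. Exchange with 4-methylbenzenethiol and BF3·OEt2 gives the 6,8-dibromo 4β-thioether F4. F4 is ionised with AgOSO2CF3 and 2,6-di-tert-butyl-4-methylpyridine in the presence of 15, whose 4-alkoxy group is inert to the soft promoter and whose only free carbon is C6. This gives the dimer with a 4β-(2-ethoxyethoxy) group on the lower unit F5. F5 is then activated with BF3·OEt2 at −78 °C in the presence of 8 and comes back to the route at 18.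

Step 12. AgOSO2CF3-induced ionisation of the hindered C4–S bond may be slow, giving acid time to cleave or scramble the 4→6 bond or letting attack at C6 of 8 compete. The fallback changes the leaving group and sets out from 17. Oxidation with mCPBA (CH2Cl2, −78 °C) gives the dimer sulfoxide F6 (mixture at sulfur). F6 is activated with Tf2O and 2,6-di-tert-butyl-4-methylpyridine at −78 °C in the presence of 8, ionising fast at low temperature, and comes back to the route at 18.

Further compounds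
F1 | step 2 | racemic 6 (equimolar 6 and its enantiomer) | CC1(C)OB(OC1(C)C)[C@H]1[C@H](OCC)c2c(OCc3ccccc3)cc(OCc3ccccc3)cc2O[C@@H]1c1ccc(OCc2ccccc2)c(OCc2ccccc2)c1.CC1(C)OB(OC1(C)C)[C@@H]1[C@@H](OCC)c2c(OCc3ccccc3)cc(OCc3ccccc3)cc2O[C@H]1c1ccc(OCc2ccccc2)c(OCc2ccccc2)c1
F2 | step 2 | racemic 7 (equimolar 7 and its enantiomer) | O[C@H]1[C@H](OCC)c2c(OCc3ccccc3)cc(OCc3ccccc3)cc2O[C@@H]1c1ccc(OCc2ccccc2)c(OCc2ccccc2)c1.O[C@@H]1[C@@H](OCC)c2c(OCc3ccccc3)cc(OCc3ccccc3)cc2O[C@H]1c1ccc(OCc2ccccc2)c(OCc2ccccc2)c1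
F3 | step 2 | racemic 8 (racemic tetra-O-benzylcatechin) | O[C@H]1Cc2c(OCc3ccccc3)cc(OCc3ccccc3)cc2O[C@@H]1c1ccc(OCc2ccccc2)c(OCc2ccccc2)c1.O[C@@H]1Cc2c(OCc3ccccc3)cc(OCc3ccccc3)cc2O[C@H]1c1ccc(OCc2ccccc2)c(OCc2ccccc2)c1
F4 | step 11 | 6,8-dibromo-4β-[(4-methylphenyl)sulfanyl]-hepta-O-benzyl epicatechin gallate | O=C(O[C@@H]1[C@@H](Sc2ccc(C)cc2)c2c(OCc3ccccc3)c(Br)c(OCc3ccccc3)c(Br)c2O[C@@H]1c1ccc(OCc2ccccc2)c(OCc2ccccc2)c1)c1cc(OCc2ccccc2)c(OCc2ccccc2)c(OCc2ccccc2)c1
F5 | step 11 | protected dimer as 17 with 4β-(2-ethoxyethoxy) in place of the sulfanyl group | O=C(O[C@@H]1[C@@H](c2c(OCc3ccccc3)c(Br)c3c(c2OCc2ccccc2)[C@H](OCCOCC)[C@@H](OC(=O)c2cc(OCc4ccccc4)c(OCc4ccccc4)c(OCc4ccccc4)c2)[C@@H](c2ccc(OCc4ccccc4)c(OCc4ccccc4)c2)O3)c2c(OCc3ccccc3)c(Br)c(OCc3ccccc3)c(Br)c2O[C@@H]1c1ccc(OCc2ccccc2)c(OCc2ccccc2)c1)c1cc(OCc2ccccc2)c(OCc2ccccc2)c(OCc2ccccc2)c1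
F6 | step 12 | sulfoxide of 17 (4β-[(4-methylphenyl)sulfinyl], mixture at sulfur) | O=C(O[C@@H]1[C@@H](c2c(OCc3ccccc3)c(Br)c3c(c2OCc2ccccc2)[C@H](S(=O)c2ccc(C)cc2)[C@@H](OC(=O)c2cc(OCc4ccccc4)c(OCc4ccccc4)c(OCc4ccccc4)c2)[C@@H](c2ccc(OCc4ccccc4)c(OCc4ccccc4)c2)O3)c2c(OCc3ccccc3)c(Br)c(OCc3ccccc3)c(Br)c2O[C@@H]1c1ccc(OCc2ccccc2)c(OCc2ccccc2)c1)c1cc(OCc2ccccc2)c(OCc2ccccc2)c(OCc2ccccc2)c1
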